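| flask | substrate | reagent | remark | time |
|---|---|---|---|---|
| Tuesday's | 0.70 mM | 0.50 mM | run made earlier |  |
| Sunday's | 1.1 mM | 0.50 mM | run made earlier |  |
| Wednesday's | 0.50 mM | 1 mM | run made earlier |  |
| flask | 0.50 mM | 0.500 mM |  | 4.0 min |

- Tuesday's (time / min: bis adduct / %, side product / %): 0.417: 6.0, 87.0; 0.833: 7.9, 90.1; 2.00: 8.2, 89.6; 5.00: 8.8, 90.8
- Sunday's (time / min: bis adduct / %, side product / %): 0.667: 2.9, 81.6; 1.50: 1.4, 83.0; 3.00: 1.0, 82.6; 5.00: 1.4, 83.8
- Wednesday's (time / min: bis adduct / %, side product / %): 1.33: 30.9, 67.1; 2.50: 32.6, 67.1; 4.00: 33.7, 67.6; 5.00: 32.0, 68.4

(each reading ± 1 percentage point)

- a species is counted by the substrate in it: one side product counts as two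
- what was read earlier has a scatter of 1 percentage point, one standard deviation
- the reaction counts as stopped when no species that holds the substrate changes by six tenths of a point or more over the second half of the time

- which holds at 4.0 min: what has brought the reaction to rest, or that it has not come to rest (it is still moving / the reagent has run out first / all of the substrate has reacted)
- the bis adduct standing at 4.0 min, as a percentage of the substrate charged
- the side product standing at 4.0 min, as a percentage of the substrate charged

Sunday's run cannot have turned all its substrate into the two products we read, for its last readings add up to 85.2%, while Tuesday's and Wednesday's close at 99.6% and 100%. We read the side product as two substrate on one reagent, which gives the bench rule that, for the substrate to end wholly as side product, the equivalents r, reagent charged over substrate charged, must reach 0.5. Sunday's run has r = 0.455, and reagent looks like the limiting reagent there.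

That rule is only a floor. We read the bis adduct as one substrate on two reagent, so a finished flask uses b = 0.5 y_O + 2 y_D of reagent per substrate, with y the fractions of the substrate charged. In Tuesday's run the bis adduct is the small correction, so we follow ρ = y_D/y_O. Tuesday's readings after its first give ρ = 0.0921 at r = 0.714, and Wednesday's give 0.478 at r = 2.00. The rise of ρ per equivalent, the gain g, is therefore 0.300.

For the flask, r = 1.00, so our line gives ρ = 0.178, that is 15.1% bis adduct and 84.9% side product. Then b = 0.726, less than r, so we expect the substrate to go first, with 27.4% of the reagent left. Tuesday's run, on the same reagent charge, is flat within the scatter from 0.833 min, so we take the flask to be at rest by 4.0 min.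

The forecast, which reads “so substrate runs out first, with reagent to spare”, gave all of the substrate has reacted as the state of the flask, with 16% bis adduct and 84% side product. The flask gives: all of the substrate has reacted, with 15.4% bis adduct and 84.3% side product.

    2 substrate → homo dimer (k = 1.10 /M/s)
    substrate + single product → side product (k = 2500 /M/s)
    substrate + reagent → single product (k = 350 /M/s)
    reagent + single product → bis adduct (k = 360 /M/s)

At 0.0438 min in the flask, single product passes into side product at 5.45 times its rate into bis adduct. By 0.400 min the step to side product has 98% of its turnover up to 4.0 min behind it, and the early samples are the ones to watch. Against g's ρ of 0.178, the flask shows 0.183. With 0.12 mM of substrate, r = 4.17, and g gives ρ = 1.13, or 53.1% bis adduct; that neighbour flask computes to 52.5%.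

All runs were generated by integration for substances that don't exist; noise was put on by code.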